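The route rests on undoing the C8–C9 bond of the ten-membered ring while re-forming C6–C1, a retro oxy-Cope. The handle is the position of the syn-oxygenated carbons C8 and C9 directly between C7 and the E C1=C10 double bond. Read backwards, they are the termini of two enol ethers carried by the neighbouring atoms C6 and C1 of a six-membered ring whose own double bond is the Z C4=C5 olefin. One anionic [3,3] shift therefore delivers the carbocycle, the E olefin, the C6 ketone and both carbinol centres. Its precursor is a trans-1,2-dialkenyl-3-methylcyclohex-2-en-1-ol with an (E)-PMB-oxyvinyl group on C6 and an (E)-MOM-oxypropenyl group on C1, the C1 centre being bought as a p-menthadienol.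

Key step: step 9

Remark on numbering: germacrane locants are used for all ring compounds (ring C1–C10, lactone C11–C13, C14 on C10, C15 on C4). PMB = 4-methoxybenzyl, MOM = methoxymethyl, TES = triethylsilyl.
Remark on configuration: the target is read as (1R,6S,7S,8R,9S,10R), with a cis-fused lactone (H6 and H7 on one face) and a trans-configured epoxide. C9 has the descriptor R while C10 is sp2 (C8 then outranks C10) and becomes S on epoxidation with no change in space, so the ring-expanded ketone is (8R,9R).
Assumption: 8 is bought as the (1S,4R) isomer. Its carbinol centre is lost in step 3, so the epimer or a mixture would serve equally.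

Step 1
Reactants: 1 4-methoxybenzyl alcohol; 2 trichloroethylene
Product: 5 4-methoxybenzyl ethynyl ether, via dichlorovinyl ether 3 (not isolated), via lithium acetylide 4 (not isolated)
Conditions: KH, THF, 0 °C; 2, −50 °C → rt; nBuLi (2.2 equiv), −78 → −40 °C; MeOH, −78 °C
Reagents that add atoms: none
Why: One-flask ynol ether synthesis in which the potassium alkoxide adds to trichloroethylene by elimination–addition to give 3 and nBuLi then effects dehydrochlorination plus Cl/Li exchange to acetylide 4, which is protonated and kept cold because benzyl alkynyl ethers rearrange on warming.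

Step 2
Reactants: 5 4-methoxybenzyl ethynyl ether
Product: 7 (E)-2-iodoethenyl 4-methoxybenzyl ether, via alkenylzirconocene 6 (not isolated)
Conditions: Cp2Zr(H)Cl, THF, 0 °C → rt; I2 (1 equiv), −78 °C
Reagents that add atoms: iodine, II
Why: Hydrozirconation is a syn addition that places zirconium on the terminal carbon remote from oxygen, and iodinolysis of the C–Zr bond proceeds with retention, so only the E iodide should form.

Step 3
Reactants: 8 (1S,4R)-p-mentha-2,8-dien-1-ol
Product: 9 (S)-isopiperitenone
Conditions: pyridinium chlorochromate (C5H5NH)[CrO3Cl], Celite, CH2Cl2, rt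
Reagents that add atoms: pyridinium chlorochromate, [O-][Cr](=O)(=O)Cl.c1cc[nH+]cc1
Why: Babler–Dauben oxidative transposition in which the tertiary allylic chromate ester undergoes a [3,3] shift and is oxidised to the enone, the carbonyl oxygen coming from chromium, while the base-sensitive C1 stereocentre is untouched under these non-basic conditions.

Step 4
Reactants: 7 (E)-2-iodoethenyl 4-methoxybenzyl ether; 9 (S)-isopiperitenone
Product: 12 TES ether of the (1S,6S) trans-dialkenyl carbinol, via alkenyllithium 10 (not isolated), via lithium alkoxide 11 (not isolated)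
Conditions: 7, tBuLi (2 equiv), Et2O, −78 °C; 9, −78 °C; Et3SiOTf, 2,6-lutidine, −78 → −20 °C
Reagents that add atoms: triethylsilyl triflate, CC[Si](CC)(CC)OS(=O)(=O)C(F)(F)F
Why: Iodine–lithium exchange with retention is followed by 1,2-addition of the alkenyllithium to the carbonyl face opposite the neighbouring pseudo-equatorial isopropenyl group (equatorial trajectory), which sets C6 with the two alkenyl groups trans, and O-silylation of 11 in the same flask masks the carbinol for the next three steps.

Step 5
Reactants: 12 TES ether of the trans-dialkenyl carbinol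
Product: 14 C9 primary alcohol (C10 epimers), via alkylborane 13 (not isolated)
Conditions: 9-BBN, THF, 0 °C → rt; H2O2, NaOH aq, 0 °C
Reagents that add atoms: hydrogen peroxide, OO
Why: Brown hydroboration–oxidation in which 9-BBN selects the unhindered 1,1-disubstituted alkene over the trisubstituted ring olefin and over the enol ether, whose boron-accepting carbon C7 is neopentyl, and the C10 epimer mixture is of no consequence because C10 becomes sp2 again.

Step 6
Reactants: 14 C9 primary alcohol
Product: 15 C9 aldehyde (C10 epimers)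
Conditions: (nPr4N)[RuO4] (cat), NMO, 4 Å MS, CH2Cl2, 0 °C → rt
Reagents that add atoms: none
Why: Ley–Griffith oxidation runs under neutral conditions that spare the acid-labile β-alkoxyvinyl carbinol ether and stops at the aldehyde.

Step 7
Reactants: 15 C9 aldehyde; 16 chloromethyl methyl ether
Product: 18 TES ether of the bis(enol ether), via potassium enolate 17 (not isolated)
Conditions: KN(SiMe3)2, THF–DMPU, −78 °C; 16, −78 → −40 °C
Reagents that add atoms: none
Why: O-alkylation of a potassium aldehyde enolate by a hard chloromethyl ether in a dipolar medium, in which the oxido group settles trans to the very bulky C1 ring substituent and cis to the methyl group so that the E enol ether should result, and in which C1 cannot epimerise because no ketone is left.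

Step 8
Reactants: 18 TES ether of the bis(enol ether)
Product: 19 (1S,6S)-1-[(E)-2-(PMB-oxy)ethenyl]-6-[(E)-1-(MOM-oxy)prop-1-en-2-yl]-3-methylcyclohex-2-en-1-ol
Conditions: nBu4NF, THF, 0 °C; chromatography on Et3N-deactivated silica
Reagents that add atoms: none
Why: Fluoride-induced desilylation under basic conditions frees the tertiary alcohol without touching either enol ether.

Step 9
Reactants: 19 trans-bis(alkoxyalkenyl)cyclohexenol
Product: 22 (2Z,6E,8R,9R)-8-(MOM-oxy)-9-(PMB-oxy)-3,7-dimethylcyclodeca-2,6-dien-1-one, via potassium alkoxide 20 (not isolated), via potassium dienolate 21 (not isolated)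
Conditions: KH, 18-crown-6, THF, 0 °C → rt; cannulation into AcOH–THF, −78 °C
Reagents that add atoms: none
Why: KH turns the C6 carbinol into alkoxide 20, whose charge weakens the C6–C1 bond and drives a concerted [3,3] shift that joins the two enol-ether carbons C8 and C9 and releases the cross-conjugated dienolate 21, which is protonated at C7 on inverse quench to give 22. The closest known reaction type is the anionic oxy-Cope ring expansion of trans-1,2-dialkenylcyclohexanols and -cyclohexenols to (E)-cyclodec-5-enones, in which single enol-ether termini are tolerated, the case with an alkoxy group on both termini being the demanding member of this class. The ten-membered ring is closed by four-atom ring expansion of the cyclohexene (C8–C9 made, C6–C1 lost) and not by end-to-end cyclisation, and the Z C4=C5 bond is carried over unchanged. In the chair array open to the trans-diequatorial conformer the ring bonds C6–C5 and C1–C2 are equatorial, which gives the E C1=C10 olefin, and both E enol ethers hold their oxygen equatorial, so that C8 is fixed by the C7=C8 geometry, C9 by the C9=C10 geometry, their relation is syn, and the absolute sense (8R,9R) is dictated by the C1 and C6 centres. The step needs chair over boat, the exocyclic C7=C8 bond instead of the ring C4=C5 bond as partner, and survival of the C8 ether in 21. The first two are secured by the equatorial side chains (the ring olefin could be reached only from an axial side chain through a boat) and the third by the C8–O bond lying close to the nodal plane of the newly formed dienolate and by the quench at −78 °C.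

Step 10
Reactants: 22 ring-expanded dienone; 23 methyl iodoacetate
Product: 25 (7R,8R,9R) C7-(methoxycarbonylmethyl) ketone, via lithium dienolate 24 (not isolated)
Conditions: LiN(iPr)2, THF, −78 °C; 23, DMPU, −78 → −45 °C
Reagents that add atoms: none
Why: Kinetic α′-deprotonation of the enone removes the peripheral C7–H (the reverse of the protonation in step 9) and the regenerated Z(O)-dienolate undergoes SN2 alkylation from the outside of the ring, which sets C7 with the new chain trans to the C8 ether, the reactive iodide keeping the temperature below that at which the C8 alkoxide is expelled.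

Step 11
Reactants: 25 keto ester
Product: 27 (6S,7S,8R,9R) cis-fused γ-lactone, via hydroxy ester 26 (not isolated)
Conditions: NaBH4, CeCl3·7H2O, MeOH, −78 → 0 °C; PPTS (cat), CH2Cl2, rt
Reagents that add atoms: none
Why: Luche reduction delivers hydride in 1,2 fashion from the ring periphery, the face turned away from the transannular C1=C10 bond, which leaves O6 on the same side as the C7 side chain (sets C6), and the cis γ-hydroxy ester 26 closes to the cis-fused lactone with loss of methanol.

Step 12
Reactants: 27 cis-fused γ-lactone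
Product: 30 α-methylene lactone, via Mannich base 28 (not isolated), via ammonium iodide 29 (not isolated)
Conditions: LiN(iPr)2, THF, −78 °C; [CH2=NMe2]I, −78 °C → rt; MeI, THF, rt; NaHCO3 aq, CH2Cl2, rt
Reagents that add atoms: N,N-dimethylmethyleneiminium iodide, C=[N+](C)C.[I-]
Why: Eschenmoser methylenation (Mannich reaction of the lactone enolate, N-quaternisation, Hofmann-type β-elimination) installs C13, and the lactone enolate has no β-leaving group so C7 and C8 are not at risk.

Step 13
Reactants: 30 α-methylene lactone
Product: 31 C8 alcohol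
Conditions: DDQ, CH2Cl2–pH 7 buffer, 0 °C
Reagents that add atoms: none
Why: Oxidative PMB cleavage by hydride abstraction with DDQ is neutral and leaves the MOM acetal, the olefins and the α-methylene lactone alone, while the buffer and short contact time disfavour translactonisation to O8.

Step 14
Reactants: 31 C8 alcohol
Product: 32 C8 isobutyrate
Conditions: (iPrCO)2O, DMAP (cat), Et3N, CH2Cl2, 0 °C
Reagents that add atoms: isobutyric anhydride, CC(C)C(=O)OC(=O)C(C)C
Why: DMAP-catalysed acyl transfer (Steglich-type acylation) esterifies the only free hydroxyl group.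

Step 15
Reactants: 32 C8 isobutyrate
Product: 34 C9 allylic alcohol, via bromomethyl ether 33 (not isolated)
Conditions: Me2BBr, CH2Cl2, −78 °C; NaHCO3 aq–THF
Reagents that add atoms: none
Why: Dialkylboron bromide acetal cleavage takes place at the methoxy oxygen at −78 °C to give 33, which is hydrolysed on bicarbonate work-up, so the allylic C9–O bond is never ionised and the ester, the lactone and the acid-sensitive 1(10),4-diene survive.

Step 16
Reactants: 34 C9 allylic alcohol
Product: 35 target CNP0110853.1
Conditions: mCPBA, NaHCO3, CH2Cl2, −20 → 0 °C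
Reagents that add atoms: 3-chloroperbenzoic acid, OOC(=O)c1cccc(Cl)c1
Why: Prilezhaev epoxidation in which the strained E C1=C10 olefin is the most nucleophilic alkene (C4=C5 is deactivated by the allylic lactone oxygen, C11=C13 is electron-poor) and is open only on its outer face in the conformer with a pseudo-equatorial C9–OH, whose large O–C9–C10=C1 dihedral suits hydrogen-bond guidance of a peracid and leads to the (1R,10R) threo epoxy alcohol, whereas a vanadium-bound peroxide would need the small-dihedral conformer and the opposite face.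

Compound list
1 | 4-methoxybenzyl alcohol | COc1ccc(CO)cc1 | starting material
2 | trichloroethylene | ClC=C(Cl)Cl | starting material
3 | (E)-1,2-dichloroethenyl 4-methoxybenzyl ether | COc1ccc(CO/C(Cl)=C\Cl)cc1 | intermediate
4 | lithium (4-methoxybenzyloxy)acetylide | COc1ccc(COC#C[Li])cc1 | intermediate
5 | 1-[(ethynyloxy)methyl]-4-methoxybenzene | COc1ccc(COC#C)cc1 | intermediate
6 | chlorobis(cyclopentadienyl)[(E)-2-(4-methoxybenzyloxy)ethenyl]zirconium | COc1ccc(CO/C=C/[Zr](Cl)(C2C=CC=C2)C2C=CC=C2)cc1 | intermediate
7 | 1-{[(E)-2-iodoethenyl]oxymethyl}-4-methoxybenzene | COc1ccc(CO/C=C/I)cc1 | intermediate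
8 | (1S,4R)-1-methyl-4-(prop-1-en-2-yl)cyclohex-2-en-1-ol | C1=C[C@@](C)(O)CC[C@H]1C(C)=C | starting material
9 | (6S)-3-methyl-6-(prop-1-en-2-yl)cyclohex-2-en-1-one, (S)-isopiperitenone | O=C1C=C(C)CC[C@H]1C(C)=C | intermediate
10 | (E)-2-(4-methoxybenzyloxy)ethenyllithium | COc1ccc(CO/C=C/[Li])cc1 | intermediate
11 | lithium (1S,6S)-1-[(E)-2-(4-methoxybenzyloxy)ethenyl]-3-methyl-6-(prop-1-en-2-yl)cyclohex-2-en-1-olate | [Li]O[C@@]1(/C=C/OCc2ccc(OC)cc2)C=C(C)CC[C@H]1C(C)=C | intermediate
12 | triethyl{(1S,6S)-1-[(E)-2-(4-methoxybenzyloxy)ethenyl]-3-methyl-6-(prop-1-en-2-yl)cyclohex-2-en-1-yloxy}silane | CC[Si](CC)(CC)O[C@@]1(/C=C/OCc2ccc(OC)cc2)C=C(C)CC[C@H]1C(C)=C | intermediate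
13 | B-alkyl-9-borabicyclo[3.3.1]nonane from 12, boron on C9, C10 epimers | CC[Si](CC)(CC)O[C@@]1(/C=C/OCc2ccc(OC)cc2)C=C(C)CC[C@H]1C(C)CB1C2CCCC1CCC2 | intermediate
14 | 2-{(1S,2R)-2-[(E)-2-(4-methoxybenzyloxy)ethenyl]-4-methyl-2-(triethylsilyloxy)cyclohex-3-en-1-yl}propan-1-ol, C10 epimers | CC[Si](CC)(CC)O[C@@]1(/C=C/OCc2ccc(OC)cc2)C=C(C)CC[C@H]1C(C)CO | intermediate
15 | 2-{(1S,2R)-2-[(E)-2-(4-methoxybenzyloxy)ethenyl]-4-methyl-2-(triethylsilyloxy)cyclohex-3-en-1-yl}propanal, C10 epimers | CC[Si](CC)(CC)O[C@@]1(/C=C/OCc2ccc(OC)cc2)C=C(C)CC[C@H]1C(C)C=O | intermediate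
16 | chloromethyl methyl ether | COCCl | starting material
17 | potassium (E)-enolate of 15 (oxygen trans to C1) | CC[Si](CC)(CC)O[C@@]1(/C=C/OCc2ccc(OC)cc2)C=C(C)CC[C@H]1/C(C)=C/O[K] | intermediate
18 | triethylsilyl ether of 19, (1S,6S) | CC[Si](CC)(CC)O[C@@]1(/C=C/OCc2ccc(OC)cc2)C=C(C)CC[C@H]1/C(C)=C/OCOC | intermediate
19 | (1S,6S)-1-[(E)-2-(4-methoxybenzyloxy)ethenyl]-6-[(E)-1-(methoxymethoxy)prop-1-en-2-yl]-3-methylcyclohex-2-en-1-ol | O[C@@]1(/C=C/OCc2ccc(OC)cc2)C=C(C)CC[C@H]1/C(C)=C/OCOC | intermediate
20 | potassium alkoxide of 19 | [K]O[C@@]1(/C=C/OCc2ccc(OC)cc2)C=C(C)CC[C@H]1/C(C)=C/OCOC | intermediate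
21 | potassium dienolate of 22 (C6=C7 with O6 cis to C8, 4Z, 1(10)E, 8R,9R) | [K]O/C1=C\[C@@H](OCc2ccc(OC)cc2)[C@H](OCOC)/C(C)=C/CC/C(C)=C\1 | intermediate
22 | (2Z,6E,8R,9R)-8-(methoxymethoxy)-9-(4-methoxybenzyloxy)-3,7-dimethylcyclodeca-2,6-dien-1-one | O=C1/C=C(/C)CC/C=C(\C)[C@@H](OCOC)[C@H](OCc2ccc(OC)cc2)C1 | intermediate
23 | methyl iodoacetate | COC(=O)CI | starting material
24 | lithium dienolate of 22 (same geometry as 21) | [Li]O/C1=C\[C@@H](OCc2ccc(OC)cc2)[C@H](OCOC)/C(C)=C/CC/C(C)=C\1 | intermediate
25 | methyl 2-[(1R,3Z,7E,9R,10R)-9-(methoxymethoxy)-10-(4-methoxybenzyloxy)-4,8-dimethyl-2-oxocyclodeca-3,7-dien-1-yl]acetate | O=C1/C=C(/C)CC/C=C(\C)[C@@H](OCOC)[C@H](OCc2ccc(OC)cc2)[C@H]1CC(=O)OC | intermediate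
26 | (6S,7S,8R,9R)-6-hydroxy ester from 25 | O[C@H]1/C=C(/C)CC/C=C(\C)[C@@H](OCOC)[C@H](OCc2ccc(OC)cc2)[C@H]1CC(=O)OC | intermediate
27 | (6S,7S,8R,9R)-9-(methoxymethoxy)-8-(4-methoxybenzyloxy)-13-norgermacra-1(10)E,4Z-dien-6,12-olide, cis-fused | C1C(=O)O[C@H]2/C=C(/C)CC/C=C(\C)[C@@H](OCOC)[C@H](OCc3ccc(OC)cc3)[C@@H]12 | intermediate
28 | C11-(dimethylaminomethyl) lactone, C11 epimers | CN(C)CC1C(=O)O[C@H]2/C=C(/C)CC/C=C(\C)[C@@H](OCOC)[C@H](OCc3ccc(OC)cc3)[C@@H]12 | intermediate
29 | C11-(trimethylammoniomethyl) lactone iodide | C[N+](C)(C)CC1C(=O)O[C@H]2/C=C(/C)CC/C=C(\C)[C@@H](OCOC)[C@H](OCc3ccc(OC)cc3)[C@@H]12.[I-] | intermediate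
30 | (6S,7S,8R,9R)-9-(methoxymethoxy)-8-(4-methoxybenzyloxy)germacra-1(10)E,4Z,11(13)-trien-6,12-olide | C=C1C(=O)O[C@H]2/C=C(/C)CC/C=C(\C)[C@@H](OCOC)[C@H](OCc3ccc(OC)cc3)[C@@H]12 | intermediate
31 | (6S,7R,8R,9R)-8-hydroxy-9-(methoxymethoxy)germacra-1(10)E,4Z,11(13)-trien-6,12-olide (same spatial arrangement as 30) | C=C1C(=O)O[C@H]2/C=C(/C)CC/C=C(\C)[C@@H](OCOC)[C@H](O)[C@@H]12 | intermediate
32 | (6S,7S,8R,9R)-8-isobutyryloxy-9-(methoxymethoxy)germacra-1(10)E,4Z,11(13)-trien-6,12-olide | C=C1C(=O)O[C@H]2/C=C(/C)CC/C=C(\C)[C@@H](OCOC)[C@H](OC(=O)C(C)C)[C@@H]12 | intermediate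
33 | 9-O-bromomethyl ether of 34 | C=C1C(=O)O[C@H]2/C=C(/C)CC/C=C(\C)[C@@H](OCBr)[C@H](OC(=O)C(C)C)[C@@H]12 | intermediate
34 | (6S,7S,8R,9R)-9-hydroxy-8-isobutyryloxygermacra-1(10)E,4Z,11(13)-trien-6,12-olide | C=C1C(=O)O[C@H]2/C=C(/C)CC/C=C(\C)[C@@H](O)[C@H](OC(=O)C(C)C)[C@@H]12 | intermediate
35 | (1R,6S,7S,8R,9S,10R)-1,10-epoxy-9-hydroxy-8-isobutyryloxygermacra-4Z,11(13)-dien-6,12-olide, CNP0110853.1 | C=C1C(=O)O[C@H]2/C=C(/C)CC[C@H]3O[C@]3(C)[C@@H](O)[C@H](OC(=O)C(C)C)[C@@H]12 | target

Total step count: 16. Longest linear sequence: 15 steps (steps 1, 2 and 4–16). The branch from 8 counts 14.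

Steps most likely to fail

Step 9. The two donor-substituted termini may slow the shift so much that the temperature it needs allows the dienolate to expel the C8 alkoxide (E1cB), and part of the material may pass through a boat. The fallback accepts the elimination and installs O8 after the ring expansion.
- From 19, the same base at 40–50 °C without the cold quench should give, by the shift and loss of the benzylic alkoxide, (2Z,6E,8S,9E)-8-(methoxymethoxy)-3,7-dimethylcyclodeca-2,6,9-trien-1-one F1. C9 of F1 still carries the transferred chirality.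
- Copper-catalysed conjugate borylation (CuCl, NaOtBu, a Josiphos-type ligand, B2pin2, MeOH, THF) should attack the less substituted enone terminus C8 under ligand control and give the C8 pinacolboryl ketone F2.
- NaBO3·4H2O oxidises the C–B bond with retention to the C8 hydroxy ketone F3.
- 4-Methoxybenzyl trichloroacetimidate with La(OTf)3 (cat) then leads back to 22.

Step 10. C-alkylation may be slow enough for loss of the C8 ether from the lithium dienolate, or for proton transfer to the extended dienolate, with loss of regio- and facial control. The fallback avoids a free basic enolate during C–C bond formation.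
- From 22, LiN(iPr)2 and Me3SiCl at −78 °C give the trimethylsilyl dienol ether F4.
- The electrophilic radical generated from 23 with Et3B and air (2,6-lutidine as silyl iodide scavenger, CH2Cl2, 0 °C) adds to C7 of this electron-rich olefin from the ring periphery under neutral conditions.
- Collapse of the iodine-transfer adduct returns the route at 25.

Step 16. Facial selectivity may be poor if the ring also populates the conformer in which the C9 hydroxyl eclipses the olefin and steers the peracid to the other face, and some attack may occur at C4=C5. The fallback replaces hydroxyl guidance by purely steric control.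
- From 34, Et3SiCl and imidazole give the 9-O-triethylsilyl ether F5, whose bulky group should hold C9–O pseudo-equatorial.
- Dimethyldioxirane in acetone at −20 °C then attacks the exposed outer face to give the silylated epoxide F6.
- Et3N·3HF in THF releases 35.

Further compounds
F1 | step 9 | (2Z,6E,8S,9E)-8-(methoxymethoxy)-3,7-dimethylcyclodeca-2,6,9-trien-1-one | O=C1/C=C(/C)CC/C=C(\C)[C@@H](OCOC)/C=C/1
F2 | step 9 | C8 pinacolboryl analogue of 22 (boron in place of the PMB-oxy group, same spatial arrangement) | O=C1/C=C(/C)CC/C=C(\C)[C@@H](OCOC)[C@H](B2OC(C)(C)C(C)(C)O2)C1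
F3 | step 9 | (2Z,6E,8R,9R)-9-hydroxy-8-(methoxymethoxy)-3,7-dimethylcyclodeca-2,6-dien-1-one | O=C1/C=C(/C)CC/C=C(\C)[C@@H](OCOC)[C@H](O)C1
F4 | step 10 | trimethylsilyl dienol ether of 22 (C6=C7, O6 cis to C8) | C[Si](C)(C)O/C1=C\[C@@H](OCc2ccc(OC)cc2)[C@H](OCOC)/C(C)=C/CC/C(C)=C\1
F5 | step 16 | 9-O-triethylsilyl ether of 34 | C=C1C(=O)O[C@H]2/C=C(/C)CC/C=C(\C)[C@@H](O[Si](CC)(CC)CC)[C@H](OC(=O)C(C)C)[C@@H]12
F6 | step 16 | 9-O-triethylsilyl ether of 35 | C=C1C(=O)O[C@H]2/C=C(/C)CC[C@H]3O[C@]3(C)[C@@H](O[Si](CC)(CC)CC)[C@H](OC(=O)C(C)C)[C@@H]12
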